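**Plan**

1. Cuts: C1–OH with the C2=C3 enone comes from a C1=C2 alkene (bromohydrin, then loss of HBr); the spiro cyclohexene from a Diels–Alder reaction (C5–C13′, C3–C11′); both butenone chains from enol triflates (C1–C2, C1′–C2′); each α-methylene lactone from O–C8 and C11–C7 made in one Pd annulation; C10–CH3 from tropone and MeLi.
2. Enabling feature: in the lactone-bearing seven-membered ring, the O-bearing C8 and the C11-bearing C7 are the γ- and δ-carbons of a 2,4-dienone whose carbonyl is C1 and whose α-carbon C10 carries the methyl. 2-Methylcyclohepta-2,4-dienone is therefore polarised to take carbon at C7 and oxygen at C8.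
3. Forward: seven-membered ring (tropone) → cis-fused methylene lactone (key step) → thiol-masked ketone → enol triflate → chromatographic resolution, each antipode being collected as a product of its own (steps 5 and 6).
4. The (7R,8R,10S) antipode keeps the thiol mask and receives its butenone (diene only, ring A half); the (7S,8S,10R) antipode is unmasked (dienophile only). Diels–Alder closes the cyclohexene; Stille coupling, unmasking and γ-hydroxylation follow.
5. Stereochemistry: C7/C8 cis from syn carbopalladation and closure; C10 by protonation of the enolate; absolute configuration of both halves from the one resolution; C5 and C11′ from the exo, convex-face cycloaddition; C1 from anti opening of a bromonium ion.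

Key step: step 2

Remark: in the target the centres C7′, C8′, C10′ of the spiro-lactone half are antipodal to C7, C8, C10 of the hydroxylated half, so the halves come from the two antipodes of one bicyclic intermediate. Xanthane numbering is used: seven-membered ring C1, C5–C10 (C14 = methyl on C10), lactone carbons C11–C13, side chain C2–C4 and C15, primes for the spiro-lactone half. Racemates are drawn as the enantiomer that leads to the ring A half. The configuration at C11 of the masked compounds is of no consequence, because C11 becomes sp2 again on unmasking.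

**Step 1**
Reactants: 1 tropone
Product: 3 2-methylcyclohepta-2,4-dien-1-one, via 2-methylcyclohepta-3,5-dien-1-one 2 (not isolated)
Conditions: MeLi, THF, −78 °C; aq. NH4Cl; then DBU (10 mol %), CH2Cl2, 25 °C
Reagents that add atoms: methyllithium ([Li]C)
Why: 1,8-addition of the organolithium to tropone gives the 2-methyl-3,5-dienone, and base then equilibrates it through the trienolate to the conjugated dienone with the trisubstituted C=C, in which no stereocentre remains.

**Step 2**
Reactants: 3 2-methylcyclohepta-2,4-dien-1-one; 4 2-bromoacrylic acid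
Product: 5 racemic cis-fused α-methylene lactone enone
Conditions: Pd(OAc)2 (5 mol %), KOAc (2 equiv), n-Bu4NCl, DMF, 60 °C
Reagents that add atoms: none
Why: Proposed new method: oxidative addition of zerovalent palladium to the C–Br bond of 4 (as its carboxylate) gives a 1-carboxyvinyl–Pd species that adds syn across the terminal C7=C8 bond of the dienone, carbon to the δ-carbon C7 and palladium to C8, where it is an η3-allyl (C8–C9–C10) conjugated with the C1 carbonyl; the palladium-bound carboxylate oxygen then forms O–C8 by reductive elimination, releasing zerovalent palladium and the C9=C10–C1=O enone. The closest known reaction type is the Larock heteroannulation of cyclic 1,3-dienes by vinylic or aryl halides that carry OH, NHR or CO2H, together with the Heck reaction of 2,4-dienones at the δ-carbon; a conjugated dienone as the diene and 2-bromoacrylic acid as the halide are the untested elements. The five-membered lactone closes by C–O reductive elimination from a six-membered oxapalladacycle, the oxygen going to the allyl terminus next to the new C–C bond (attack at C10 would need a seven-membered ring). C7 and C8 are created together and cis, because vinyl and Pd add to the same face and the tethered carboxylate can reach C8 only from that face. The step needs δ- over β-selectivity and C–O closure in preference to β-hydride loss: the C10 methyl shields the β-carbon C9, the syn adduct has no hydrogen syn to Pd on C7, and the closure is intramolecular.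

**Step 3**
Reactants: 5 racemic cis-fused α-methylene lactone enone
Product: 7 racemic masked ketone, via thiol adduct enone 6 (not isolated)
Conditions: PhSH (1.0 equiv), Et3N (5 mol %), THF, 0 °C; then LiBH(s-Bu)3, −78 °C; aq. NH4Cl
Reagents that add atoms: thiophenol (Sc1ccccc1)
Why: Thia-Michael addition masks the exocyclic methylene (C11 protonated on the convex face, cis to H-7) so that the 1,4-hydride reduction touches only the enone; the resulting C10=C1 enolate should be protonated anti to the lactone oxygen on C8, which places the methyl cis to the lactone, the epimer also expected to be the more stable (cis-1,3).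

**Step 4**
Reactants: 7 racemic masked ketone
Product: 8 racemic enol triflate
Conditions: KN(SiMe3)2, THF, −78 °C; PhNTf2; aq. NH4Cl
Reagents that add atoms: N-phenylbis(trifluoromethanesulfonimide) (O=S(=O)(N(c1ccccc1)S(=O)(=O)C(F)(F)F)C(F)(F)F)
Why: Kinetic deprotonation of the 2-methyl ketone occurs at the unsubstituted α-carbon C5 (the ketone is more acidic than the lactone), and O-triflation fixes the C1=C5 enol triflate without touching C10.

**Step 5**
Reactants: 8 racemic enol triflate
Product: 9 (7R,8R,10S,11S)-enol triflate
Conditions: preparative SFC, amylose tris(3,5-dimethylphenylcarbamate) stationary phase, CO2/i-PrOH, stacked injections; the fraction of the (7R,8R,10S,11S) antipode is collected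
Reagents that add atoms: none
Why: Chromatographic resolution on a chiral stationary phase separates the antipodes of a single diastereomer without chemical change, and the sulfur and fluorine atoms should allow the absolute configuration of the collected fraction to be assigned by anomalous-dispersion crystallography before use.

**Step 6**
Reactants: 8 racemic enol triflate
Product: 10 (7S,8S,10R,11R)-enol triflate
Conditions: the other fraction of the same preparative SFC runs (same stationary phase, CO2/i-PrOH), collected and freed of solvent
Reagents that add atoms: none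
Why: The other half of racemate 8 is the antipode that the spiro-lactone half needs, so collecting it as a product of its own lets the one resolution supply both halves of the target with no antipode discarded.

**Step 7**
Reactants: 9 (7R,8R,10S,11S)-enol triflate
Product: 11 masked diene half
Conditions: methyl vinyl ketone (5 equiv), Pd(OAc)2 (5 mol %), PPh3 (10 mol %), Et3N, DMF, 60 °C
Reagents that add atoms: methyl vinyl ketone (C=CC(C)=O)
Why: The Heck reaction of an enol triflate with an enone gives the (E)-dienone by syn insertion and syn β-hydride elimination, and the masked lactone leaves 11 able to act only as the diene.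

**Step 8**
Reactants: 10 (7S,8S,10R,11R)-enol triflate
Product: 13 dienophile half, via antipodal triflate sulfoxide 12 (not isolated)
Conditions: NaIO4, MeOH/H2O, 0 °C; then PhMe, CaCO3, 90 °C
Reagents that add atoms: none
Why: Periodate oxidises only the sulfide, and the sulfoxide undergoes thermal syn-elimination toward its single β-hydrogen (H-11, activated by the carbonyl) to restore the exocyclic methylene; the enol triflate carries no diene, so 13 can act only as dienophile.

**Step 9**
Reactants: 11 masked diene half; 13 dienophile half (1.5 equiv)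
Product: 14 Diels–Alder adduct
Conditions: PhMe (2 M), BHT (cat.), 90 °C, sealed tube
Reagents that add atoms: none
Why: The [4+2] cycloaddition joins C13′ (acrylate β-carbon) to C5 (the distal diene terminus) and C11′ to C3; C11′ should be set by attack on the convex lactone face (syn to H-7′), the exo orientation of the s-cis-locked lactone carbonyl fixes C3/C5 relative to C11′, and the bond to C5 has to form on the face of ring A that carries C11 and C14 (opposite to H-7, H-8 and H-10), the least secure selectivity because the C10 methyl sits on that face.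

**Step 10**
Reactants: 14 Diels–Alder adduct
Product: 15 bis-butenone adduct
Conditions: (E)-4-(tributylstannyl)but-3-en-2-one, Pd2(dba)3 (5 mol %), AsPh3, LiCl, CuI (10 mol %), NMP, 40 °C
Reagents that add atoms: (E)-4-(tributylstannyl)but-3-en-2-one (CC(=O)/C=C/[Sn](CCCC)(CCCC)CCCC)
Why: Stille coupling of the alkenyl triflate proceeds with retention of the (E)-geometry under neutral conditions, which keeps the β,γ-unsaturated ketone (C1=C2, H-3) from conjugating.

**Step 11**
Reactants: 15 bis-butenone adduct
Product: 17 unmasked adduct, via adduct sulfoxide 16 (not isolated)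
Conditions: NaIO4, MeOH/H2O, 0 °C; then PhMe, CaCO3, 90 °C
Reagents that add atoms: none
Why: Chemoselective sulfide oxidation and sulfoxide syn-elimination toward H-11 regenerate the α-methylene lactone under neutral conditions, without touching the stereocentres.

**Step 12**
Reactants: 17 unmasked adduct
Product: 19 target, via bromohydrin 18 (not isolated)
Conditions: NBS (1.05 equiv), THF/H2O (4:1), 0 °C; then Et3N, 25 °C
Reagents that add atoms: water (O)
Why: The only electron-rich alkene, C1=C2, should form its bromonium ion on the face flanked by H-3, H-5 and H-10 (the other face carries the acetyl group and C14); water opens it at the tertiary C1 from the opposite face (OH cis to C14, trans to H-5), and Et3N removes HBr from the β-bromo ketone by E1cB to give the C2=C3 enone.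

**Compound list**

1 | tropone (cyclohepta-2,4,6-trien-1-one) | O=C1C=CC=CC=C1 | starting material
2 | 2-methylcyclohepta-3,5-dien-1-one (racemic; centre lost in the next operation) | CC1C=CC=CCC1=O | intermediate
3 | 2-methylcyclohepta-2,4-dien-1-one | CC1=CC=CCCC1=O | intermediate
4 | 2-bromoacrylic acid (2-bromoprop-2-enoic acid) | C=C(Br)C(=O)O | starting material
5 | rac-(3aR,8aR)-7-methyl-3-methylidene-3,3a,4,5-tetrahydro-2H-cyclohepta[b]furan-2,6(8aH)-dione (cis-fused lactone on C7/C8, enone C9=C10(CH3)–C1=O) | C=C1C(=O)O[C@@H]2C=C(C)C(=O)CC[C@H]12 | intermediate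
6 | thiol adduct of 5: 7-methyl-3-[(phenylsulfanyl)methyl] analogue, H-3 cis to H-3a and H-8a (racemic) | O=C1O[C@@H]2C=C(C)C(=O)CC[C@@H]2[C@@H]1CSc1ccccc1 | intermediate
7 | rac-(3S,3aR,7S,8aR)-7-methyl-3-[(phenylsulfanyl)methyl]hexahydro-2H-cyclohepta[b]furan-2,6(3H)-dione (C1 ketone, 10-methyl, 11-CH2SPh; H-7, H-8, H-10, H-11 on one face; xanthane 7R,8R,10S,11S shown) | O=C1O[C@@H]2C[C@H](C)C(=O)CC[C@@H]2[C@@H]1CSc1ccccc1 | intermediate
8 | racemic enol triflate of 7 (C1(OTf)=C5), drawn as the (7R,8R,10S,11S) antipode | O=C1O[C@@H]2C[C@H](C)C(OS(=O)(=O)C(F)(F)F)=CC[C@@H]2[C@@H]1CSc1ccccc1 | intermediate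
9 | (7R,8R,10S,11S)-enol triflate | O=C1O[C@@H]2C[C@H](C)C(OS(=O)(=O)C(F)(F)F)=CC[C@@H]2[C@@H]1CSc1ccccc1 | intermediate
10 | (7S,8S,10R,11R)-enol triflate (antipode of 9) | O=C1O[C@H]2C[C@@H](C)C(OS(=O)(=O)C(F)(F)F)=CC[C@H]2[C@H]1CSc1ccccc1 | intermediate
11 | (3S,3aR,7S,8aR)-7-methyl-6-[(E)-3-oxobut-1-enyl]-3-[(phenylsulfanyl)methyl]-3,3a,4,7,8,8a-hexahydro-2H-cyclohepta[b]furan-2-one (C1 carries the butenone, C1=C5; 13-SPh) | O=C1O[C@@H]2C[C@H](C)C(/C=C/C(C)=O)=CC[C@@H]2[C@@H]1CSc1ccccc1 | intermediate
12 | sulfoxide of 10 (mixture at sulfur) | O=C1O[C@H]2C[C@@H](C)C(OS(=O)(=O)C(F)(F)F)=CC[C@H]2[C@H]1CS(=O)c1ccccc1 | intermediate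
13 | (3aS,7R,8aS)-7-methyl-3-methylidene-2-oxo-3,3a,4,7,8,8a-hexahydro-2H-cyclohepta[b]furan-6-yl trifluoromethanesulfonate (xanthane 7S,8S,10R) | C=C1C(=O)O[C@H]2C[C@@H](C)C(OS(=O)(=O)C(F)(F)F)=CC[C@@H]12 | intermediate
14 | Diels–Alder adduct: ring A half (7R,8R,10S,11S; 13-SPh) fused at C1–C5 to the cyclohexene C1=C2–C3H(Ac)–C11′–C13′H2–C5H (3S,5S), spiro at C11′ (R) to the (7′S,8′S,10′R)-lactone carrying C1′–OTf | O=C1O[C@@H]2C[C@H](C)C3=C[C@H](C(C)=O)[C@]4(C[C@@H]3C[C@@H]2[C@@H]1CSc1ccccc1)C(=O)O[C@H]1C[C@@H](C)C(OS(=O)(=O)C(F)(F)F)=CC[C@H]14 | intermediate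
15 | as 14 with (E)-3-oxobut-1-enyl on C1′ in place of OTf | O=C1O[C@@H]2C[C@H](C)C3=C[C@H](C(C)=O)[C@]4(C[C@@H]3C[C@@H]2[C@@H]1CSc1ccccc1)C(=O)O[C@H]1C[C@@H](C)C(/C=C/C(C)=O)=CC[C@H]14 | intermediate
16 | sulfoxide of 15 (mixture at sulfur) | O=C1O[C@@H]2C[C@H](C)C3=C[C@H](C(C)=O)[C@]4(C[C@@H]3C[C@@H]2[C@@H]1CS(=O)c1ccccc1)C(=O)O[C@H]1C[C@@H](C)C(/C=C/C(C)=O)=CC[C@H]14 | intermediate
17 | 1-deoxy-1,2-didehydro-2,3-dihydro precursor of the target (C1=C2, H-3; both α-methylene lactones present) | C=C1C(=O)O[C@@H]2C[C@H](C)C3=C[C@H](C(C)=O)[C@]4(C[C@@H]3C[C@H]12)C(=O)O[C@H]1C[C@@H](C)C(/C=C/C(C)=O)=CC[C@H]14 | intermediate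
18 | bromohydrin of 17: OH on C1 (cis to C14), Br on C2 (trans to OH) | C=C1C(=O)O[C@@H]2C[C@H](C)[C@@]3(O)[C@@H](Br)[C@H](C(C)=O)[C@]4(C[C@@H]3C[C@H]12)C(=O)O[C@H]1C[C@@H](C)C(/C=C/C(C)=O)=CC[C@H]14 | intermediate
19 | CNP0168949.2 (1S,5S,7R,8R,10S,11′R,7′S,8′S,10′R) | C=C1C(=O)O[C@@H]2C[C@H](C)[C@@]3(O)C=C(C(C)=O)[C@]4(C[C@@H]3C[C@H]12)C(=O)O[C@H]1C[C@@H](C)C(/C=C/C(C)=O)=CC[C@H]14 | target

**Step count and risks**

Total steps: 12; steps 5 and 6 are the two collected fractions of one chromatographic separation, listed apart because each antipode is a product of its own. Longest linear sequence: 10 (steps 1–5, 7 and 9–12, or steps 1–4, 6 and 8–12).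

Step 2 (proposed new method). What may go wrong: after carbopalladation the palladium intermediate loses palladium hydride (also possible from the C10 methyl when palladium sits on C10) or is protonated instead of closing the C–O bond, carbon is delivered to C9, or 4 loses HBr and polymerises under the basic conditions. Fallback with known reaction types, from 3 back to 5: 1,6-conjugate addition of the cuprate Li[Cu(C(=CH2)CO2t-Bu)2] to 3, with α-protonation of the dienolate, should give the β,γ-unsaturated keto ester tert-butyl 2-(4-methyl-5-oxocyclohept-2-en-1-yl)acrylate F1 (C10 epimers). Iodolactonisation (I2, MeCN) should close the cis lactone onto C8 with loss of the tert-butyl group and place iodine on C9, giving the 9-iodo cis-lactone ketone F2. DBU then removes HI from this β-iodo ketone and gives 5.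

Step 9. What may go wrong: bond formation at C5 on the face anti to C14, which would lead into the C5-epimeric series, and slow cycloaddition of two electron-poor partners. Fallback that replaces the kinetically controlled cycloaddition by an anionic annulation, from 7 to 19: the chromatography of steps 5 and 6 is applied to 7 and gives the (7R,8R,10S,11S)-masked ketone F3 and the (7S,8S,10R,11R)-masked ketone F4. F4 is taken through step 4 (which then gives 10) and step 8 to 13. LiN(i-Pr)2 forms the C5 enolate of F3, which adds to 13 (C5–C13′). In the same flask the resulting lactone enolate adds to (E)-4-nitrobut-3-en-2-one at the carbon β to nitro (C11′–C3), and the nitronate closes onto the C1 ketone (Henry reaction) to give the nitro ketol F5. Because the Henry step is reversible and C5/C10 are enolisable in the open form, the trans-fused ketol with equatorial C14 and C13′ can accumulate. DBU eliminates nitrous acid from the β-nitro ketone to give the γ-hydroxy enone triflate F6. Stille coupling as in step 10 gives the hydroxy bis-butenone sulfide F7, and NaIO4 then heat as in step 11, through the sulfoxide F8, gives 19.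

Step 3. What may go wrong: protonation of the C10 enolate on the face syn to the lactone oxygen (10-epimer), or 1,2-reduction of the enone. Fallback in which the C10 centre is set by C-methylation instead of protonation, from 1 to 7: LiAlH4 1,8-reduction of 1 gives cyclohepta-3,5-dien-1-one F9. DBU isomerises it to cyclohepta-2,4-dien-1-one F10. Annulation with 4 as in step 2 gives the 10-demethyl cis-fused α-methylene lactone enone F11, and PhSH gives its thiol adduct F12. LiBH(s-Bu)3 followed by MeI then gives 7. If the enolate takes electrophiles on the face syn to the lactone oxygen, this places the methyl, and not the hydrogen, cis to the lactone; C10 remains epimerisable in either case.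

**Further compounds**

F1 | step 2 | tert-butyl 2-(4-methyl-5-oxocyclohept-2-en-1-yl)acrylate (C10 epimers) | CC(C)(C)OC(=O)C(=C)[C@@H]1C=CC(C)C(=O)CC1
F2 | step 2 | 9-iodo cis-lactone ketone (I trans to the lactone oxygen, C10 epimers) | C=C1C(=O)O[C@@H]2[C@@H](I)C(C)C(=O)CC[C@H]12
F3 | step 9 | (7R,8R,10S,11S)-masked ketone (single antipode of 7) | O=C1O[C@@H]2C[C@H](C)C(=O)CC[C@@H]2[C@@H]1CSc1ccccc1
F4 | step 9 | (7S,8S,10R,11R)-masked ketone (antipode of F3) | O=C1O[C@H]2C[C@@H](C)C(=O)CC[C@H]2[C@H]1CSc1ccccc1
F5 | step 9 | nitro ketol (C1–OH, C2–NO2, C3–Ac; C2/C3 epimers; 13-SPh; C1′–OTf) | O=C1O[C@@H]2C[C@H](C)[C@@]3(O)C([N+](=O)[O-])C(C(C)=O)[C@]4(C[C@@H]3C[C@@H]2[C@@H]1CSc1ccccc1)C(=O)O[C@H]1C[C@@H](C)C(OS(=O)(=O)C(F)(F)F)=CC[C@H]14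
F6 | step 9 | γ-hydroxy enone triflate (13-SPh; C1′–OTf) | O=C1O[C@@H]2C[C@H](C)[C@@]3(O)C=C(C(C)=O)[C@]4(C[C@@H]3C[C@@H]2[C@@H]1CSc1ccccc1)C(=O)O[C@H]1C[C@@H](C)C(OS(=O)(=O)C(F)(F)F)=CC[C@H]14
F7 | step 9 | 13-(phenylsulfanyl)-11,13-dihydro derivative of 19 | O=C1O[C@@H]2C[C@H](C)[C@@]3(O)C=C(C(C)=O)[C@]4(C[C@@H]3C[C@@H]2[C@@H]1CSc1ccccc1)C(=O)O[C@H]1C[C@@H](C)C(/C=C/C(C)=O)=CC[C@H]14
F8 | step 9 | sulfoxide of F7 (mixture at sulfur) | O=C1O[C@@H]2C[C@H](C)[C@@]3(O)C=C(C(C)=O)[C@]4(C[C@@H]3C[C@@H]2[C@@H]1CS(=O)c1ccccc1)C(=O)O[C@H]1C[C@@H](C)C(/C=C/C(C)=O)=CC[C@H]14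
F9 | step 3 | cyclohepta-3,5-dien-1-one | O=C1CC=CC=CC1
F10 | step 3 | cyclohepta-2,4-dien-1-one | O=C1C=CC=CCC1
F11 | step 3 | racemic 10-demethyl cis-fused α-methylene lactone enone | C=C1C(=O)O[C@@H]2C=CC(=O)CC[C@H]12
F12 | step 3 | thiol adduct of F11 (racemic) | O=C1O[C@@H]2C=CC(=O)CC[C@@H]2[C@@H]1CSc1ccccc1
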